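How much G does each set-up leave, and which way of charging gives most?

| flask | D | Q | remark | time |
|---|---|---|---|---|
| birch | 17 mM | 20.4 mM | run made earlier |  |
| ash | 34 mM | 20.4 mM | run made earlier |  |
| Saturday's | 17 mM | 20.4 mM (fed, over 2.00 d) | a stirred flask in which Q is dosed at a steady rate over 2.00 d without added volume, worked up at 2.5 d | 2.5 d |
| Tuesday's | 17 mM | 20.4 mM | a single well-mixed tank run continuously and read at steady state, 2.5 d in it on average |  |
| Sunday's | 17 mM | 20.4 mM | a closed flask charged with all of it at once and left for 2.5 d | 2.5 d |
| Thursday's | 17 mM (fed, over 2.00 d) | 20.4 mM | a stirred flask in which D is dosed at a steady rate over 2.00 d without added volume, worked up at 2.5 d | 2.5 d |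

birch run (percent of the D charged)

| time / d | G / % | D / % |
|---|---|---|
| 0.500 | 19 | 49 |
| 1.04 | 33 | 33 |
| 1.67 | 41 | 18 |
| 2.08 | 47 | 14 |
| 2.50 | 48 | 10 |

ash run (percent of the D charged)

| time / h | G / % | D / % |
|---|---|---|
| 1.00 | 1 | 91 |
| 2.00 | 0 | 78 |
| 3.00 | 0 | 71 |
| 6.00 | 5 | 55 |
| 12.0 | 13 | 38 |

(scatter of a reading: 2 percentage points)

- order of the set-ups by the amount of G at the outlet or at the end, in percent of the D put in, highest first (Saturday's / Tuesday's / Sunday's / Thursday's)
- amount of G at the outlet or at the end, in percent of the D put in, Saturday's
- amount of G at the outlet or at the end, in percent of the D put in, Tuesday's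
- amount of G at the outlet or at the end, in percent of the D put in, Sunday's
- amount of G at the outlet or at the end, in percent of the D put in, Thursday's

- the stated concentrations are those of everything mixed, before any reaction; amounts are the same in each set-up
- the feed brings no volume worth counting
- the earlier runs were made in a closed, stirred flask

Note for whoever takes over the bench, with our own reckoning:

1. In the flask: Sunday's holds D and Q, mixed at once, with Q per D, called r, at 1.20. Birch had the same charge.

2. Two ways out: by 12.0 h, 21.1 mM of the D in the ash run had reacted, more than its 20.4 mM of Q. The margin is 0.680 mM, against a scatter of 2 percentage points of the 34 mM charged, so we take it, on this one reading, that some D goes a way that uses no Q.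

3. The rule: at its last reading birch shows G 48% and D 10%. The odds, G over the rest of the D lost, read 1.14. We take the odds as c times r, where c is the split (a selectivity factor), read from birch as 0.952.

4. When you come: at 2.5 d expect Sunday's to look like that last birch reading, about 48% G.

5. Do not hold Q back: at the start of Saturday's feed Q is at zero, so the odds start at zero, and we expect that flask lowest. Thursday's doses D until 2.00 d, leaving 0.500 d before work-up, so we expect D left and G below Sunday's. We place Tuesday's third.

The forecast gives the same order, Sunday's > Thursday's > Tuesday's > Saturday's, with 28%, 40%, 49% and 46% in the order asked, and says “Q starved early, so dimerisation dominates”.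

The flasks give Sunday's > Thursday's > Tuesday's > Saturday's: Saturday's 25.8%, Tuesday's 37.8%, Sunday's 47.7%, Thursday's 42.2%.

    2 D → E (k = 0.0220 /M/min)
    D + Q ⇌ Z (K = 65.0 /M, k = 0.0310 /M/min)
    Z → G (k = 0.00300 /min)

In Sunday's, odds of 1.14 give a reckoned share of 53.3% of the D lost going to G. With 89.2% of D lost by 2.50 d, that reckons 47.6%, and the flask gives 47.7%; birch had the same charge, so this is no test of c. The neighbour is Sunday's with 51 mM of Q, so r is 3.00 and the odds are 2.86, which gives a reckoned share of 74.1%. It keeps 1.5% of its D, which reckons 73.0%, and it holds 76.5% of G.

Readings and results come from a simulation with constants of no real substance, and the scatter is random.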